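(The earlier runs and the new flask come from a simulation with made-up constants; scatter was added.)

0.0427 min⁻¹ is the number I carry, the leak: the chance per minute that a target molecule turns into isomer of the product, read in the ash run between 15.0 min and 40.0 min. Over the same window the elm run reads 0.0412 min⁻¹ and the alder run 0.0409 min⁻¹, though initiator goes from 7.4 mol% to 16 mol%, so I treat the leak as a first-order step apart from the step that makes target.

| setting | ash | elm | alder | west | south-east | south | east |
|---|---|---|---|---|---|---|---|
| substrate | 0.020 M | 0.020 M | 0.020 M | 0.020 M | 0.020 M | 0.020 M (fed, over 0.800 h) | 0.020 M |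
| partner | 3 equiv | 3 equiv | 3 equiv | 3.00 equiv | 3.00 equiv | 3.00 equiv | 3.00 equiv (fed, over 0.800 h) |
| initiator | 7.4 mol% | 10 mol% | 16 mol% | 7.4 mol% | 7.4 mol% | 7.4 mol% | 7.4 mol% |
| remark | run made earlier | run made earlier | run made earlier | a single well-mixed tank run continuously and read at steady state, 1.0 h in it on average | everything together in a closed stirred flask, run for 1.0 h | all but substrate at the start; substrate goes in evenly over 0.800 h, the run ends at 1.0 h | a stirred flask in which partner is dosed at a steady rate over 0.800 h without added volume, worked up at 1.0 h |
| time |  |  |  |  | 1.0 h | 1.0 h | 1.0 h |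

| run | time / min | target / % | isomer of the product / % | substrate / % |
|---|---|---|---|---|
| ash | 3.00 | 32.6 | 4.0 | 63.4 |
| ash | 10.0 | 74.1 | 24.1 | 1.3 |
| ash | 15.0 | 61.4 | 39.4 | 0 |
| ash | 25.0 | 39.2 | 60.7 | 0 |
| ash | 40.0 | 21.1 | 77.3 | 0 |
| ash | 50.0 | 18.4 | 82.0 | 0.1 |
| ash | 60.0 | 13.1 | 84.5 | 1.0 |
| elm | 3.00 | 39.4 | 1.4 | 59.0 |
| elm | 4.00 | 49.7 | 4.9 | 44.5 |
| elm | 6.00 | 66.3 | 8.8 | 22.1 |
| elm | 10.0 | 74.3 | 27.1 | 2.6 |
| elm | 15.0 | 60.8 | 39.2 | 0 |
| elm | 25.0 | 36.7 | 62.1 | 0.8 |
| elm | 40.0 | 21.7 | 78.0 | 0.6 |
| alder | 5.00 | 73.1 | 9.1 | 18.9 |
| alder | 10.0 | 71.1 | 29.5 | 0.8 |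
| alder | 15.0 | 55.9 | 42.2 | 0.2 |
| alder | 20.0 | 45.4 | 53.6 | 0 |
| alder | 25.0 | 37.5 | 62.5 | 0.1 |
| alder | 30.0 | 31.9 | 70.7 | 0 |
| alder | 40.0 | 20.1 | 78.9 | 0.6 |

(readings scatter by 1 percentage point)

- the stated concentrations are those of everything mixed, before any reaction; amounts are the same in each set-up
- the feed brings no volume worth counting
- the earlier runs were made in a closed, stirred flask

- the set-up with the highest share of target in all that became target or isomer of the product, at the outlet or at the end ("none" if the first two lie within 2 percentage points) (west / south-east / south / east / none)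
- share of target in all that became target or isomer of the product, at the outlet or at the end, west
- share of target in all that became target or isomer of the product, at the outlet or at the end, south-east
- share of target in all that became target or isomer of the product, at the outlet or at the end, south
- share of target in all that became target or isomer of the product, at the outlet or at the end, east

I build the flask up one process at a time. With the main step by itself, substrate becoming target, each share stands at 100 %, and the ash run shows that step is quick, with substrate at 1.3 % by 10.0 min. Adding the leak, I follow one target molecule. In west it stands at a fork, leaving on average after 1.0 h or leaking, so its chance of leaving as target is 28.1 %. In south-east it is born by about 10.0 min and then faces the leak until the end, which leaves 11.8 %. In south the feed of 0.0208 min⁻¹ of the charge is slower than the 0.122 min⁻¹ the ash run consumes at first, so I let each molecule become target on arrival, and averaging the leak over those births and the quiet time after the feed gives 25.4 %. The earlier runs hold partner at 3 equiv and show no order in it, so for east I commit to no more than a place between 11.8 % and 25.4 %. The last process is a way back: a leak without return takes the ash reading at 40.0 min to 8.98 % at 60.0 min, but 13.1 % is read, so target seems to level off, as under thermodynamic rather than kinetic control, and my shares should run low. I put west ahead of south by 2.7 percentage points.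

The forecast gives 29 % for west, 13 % for south-east, 25.5 % for south and 18 % for east, picks west, and calls the decay “independent of initiator”.

The simulation picks west, with 31.1 % in west, 14.6 % in south-east, 26.5 % in south and 21.9 % in east, each of my reckoned shares lying lower, and east inside its bracket.

    initiator → 2 initiating radical (k = 1.98 × 10⁻⁴ min⁻¹)
    substrate + initiating radical → capped initiator + first chain carrier (k = 8.10 × 10⁶ M⁻¹ s⁻¹)
    partner + first chain carrier → target + second chain carrier (k = 2.57 × 10⁵ M⁻¹ s⁻¹)
    substrate + second chain carrier → released group + first chain carrier (k = 2.86 × 10⁵ M⁻¹ s⁻¹)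
    2 first chain carrier → ended chains (k = 6.20 × 10⁸ M⁻¹ s⁻¹)
    target ⇌ isomer of the product (K = 8.55, k = 0.0498 min⁻¹)

South has not come to rest at 1.0 h, although the forward half-life of target is 0.23 h, shorter than that time. South stands at 26.5 % and reaches 10.5 % at 10.0 h, so 16 points is still moving; the leak acting on that excess gives 10.8 % at 2.5 h, where the same south flask stands at 10.6 %. At 10.0 h south-east has gone from 14.6 % to 10.5 %, and east from 21.9 % to 10.5 %.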